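The route rests on the C3–C4 disconnection. It traces ring A (O8, C4–C8) back to 2,4,6-trimethylpyrylium. Methyls on C4, C6 and C8 alternate with oxygen on C5 and C7, which is the pattern left by α-addition to the cation and anti-Markovnikov hydration of both ring alkenes. The precursor is a 2,2-disubstituted 2,4,6-trimethyl-2H-pyran whose C4 carries the PMB-protected isopropenyl carbinol C1–C3. One hydroboration–oxidation adds H and OH across C1=C2, C5=C6 and C7=C8. It makes three C–O bonds and five stereocentres (C2, C5–C8) without closing a ring. Oxidative lactonisation (ring B), acylation with an alkynoic acid and a final cis-semihydrogenation deliver the labile (Z)-4-oxodecenoate.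

Key step: step 4

Numbering: C1 lactone carbonyl, C2 (Me), C3 (OAc), C4 (quaternary, Me, bonded to ring oxygen O8), C5 (lactone oxygen), C6 (Me), C7 (acyloxy), C8 (bonded to O8, bears methyl C9). The side chain is C1'–C10'. Ring A is the tetrahydropyran and ring B the δ-lactone.

Assumption: the /C=C\ notation of the side chain is read as Z (ketone and ester carbonyls cis), so the target is (2R,3S,4S,5S,6R,7R,8S,2'Z).

Design remark: free (Z)-4-oxodec-2-enoic acid exists as its cyclic pseudo-acid (5-hexyl-5-hydroxyfuran-2(5H)-one), and cis-enediones go to trans with pyridine-type bases. The chain is therefore attached as a 4-silyloxy-2-ynoate and the Z alkene is made last. The carbinol centre C4' is racemic, so every ester that still carries it is a pair of C4' epimers, and the pair converges on oxidation.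

Step 1
Reactants: 1 2-methylprop-2-en-1-ol (methallyl alcohol); 2 4-methoxybenzyl chloride
Product: 3 1-methoxy-4-{[(2-methylprop-2-en-1-yl)oxy]methyl}benzene (PMB methallyl ether)
Conditions: NaH, n-Bu4NI (cat.), THF/DMF, 0 °C → rt
Reagents that add atoms: none
Why: Williamson ether synthesis between a primary alkoxide and a reactive benzylic chloride (iodide catalysis) is dependable and creates no stereocentre.

Step 2
Reactants: 3 PMB methallyl ether; 4 tributyltin chloride
Product: 6 (Z)-tributyl{3-[(4-methoxybenzyl)oxy]-2-methylprop-2-en-1-yl}stannane, via alkoxyallyllithium 5 (not isolated)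
Conditions: s-BuLi, THF, −78 °C; then 4, −78 → 0 °C
Reagents that add atoms: none
Why: Allylic lithiation of an allyl ether followed by γ-stannylation: the anion is held in the cis (O–Li chelated) form and the soft tin electrophile takes the terminus remote from oxygen, which fixes the Z enol ether, while at −78 °C the electron-rich PMB group is slow to undergo benzylic metalation or Wittig rearrangement.

Step 3
Reactants: 6 (Z)-γ-alkoxyallylstannane; 7 2,4,6-trimethylpyrylium tetrafluoroborate
Product: 8 (2S)-2-{(1S)-1-[(4-methoxybenzyl)oxy]-2-methylprop-2-en-1-yl}-2,4,6-trimethyl-2H-pyran (3S,4S in target numbering)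
Conditions: powdered 7, 6, the unlike diastereomer of 2-{3-[3,5-bis(trifluoromethyl)phenyl]thioureido}-3,3-dimethyl-1-[2-(phenanthren-9-yl)pyrrolidin-1-yl]butan-1-one (10 mol%, the enantiomer giving 8 to be found by screening), MTBE, −60 → −30 °C; cold filtration through basic Al2O3; solution used at once
Reagents that add atoms: none
Why: Proposed new method: the insoluble salt 7 should enter the ether phase only as an ion pair whose BF4− is hydrogen-bonded to the chiral thiourea and whose cation stacks on the phenanthryl group, so that the strongly π-nucleophilic enol-ether terminus of 6 attacks one of the two enantiotopic α-carbons (the sites of highest positive charge, also chosen by organomagnesium reagents) from one face in an open SE2' transition state with loss of tin, setting C4 and C3 together with the syn O3/O8 relationship that (Z)-γ-alkoxyallylstannanes give with oxocarbenium-type electrophiles; the closest known reaction types are racemic carbon-nucleophile additions to this salt, allylstannane additions to benzopyrylium salts and anion-binding catalysis of silyl ketene acetal additions to cyclic oxocarbenium ions.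

Step 4
Reactants: 8 2H-pyran triene
Product: 11 (2S,3S)-3-[(2S,3S,4R,5R,6S)-3,5-dihydroxy-2,4,6-trimethyloxan-2-yl]-3-[(4-methoxybenzyl)oxy]-2-methylpropan-1-ol (C1,C5,C7-triol), via C1-borabicyclononyl 2H-pyran 9 (not isolated), via C1,C5,C7-triborane 10 (not isolated)
Conditions: 9-BBN (9-borabicyclo[3.3.1]nonane, 0.5 M in THF), 0 °C; BH3·THF (excess), −20 → 0 °C; then 3 M NaOH, 30% H2O2, 0 °C → rt
Reagents that add atoms: hydrogen peroxide, OO
Why: Proposed new method: 9-BBN first adds through the usual four-centre syn transition state to the only 1,1-disubstituted alkene (C1=C2), the smaller and more reactive BH3 then adds twice to the ring dienyl ether, and alkaline H2O2 replaces all three C–B bonds by C–O with retention. The closest known reaction types are hydroboration of glycal-like cyclic enol ethers, of trisubstituted cycloalkenes and of 2-methylallyl ethers with dialkylboranes, but a conjugated 2H-pyran has not been used. No ring is closed, since ring A is already present and only loses its two double bonds. Boron goes to C1, C5 and C7 because each is the less substituted alkene carbon and C5 and C7 are also the electron-rich positions of the O8–C8=C7–C6=C5 π-system. C2 is set by attack of 9-BBN on the allylic-strain-minimised conformer (C3–H eclipsing the alkene) from the side away from quaternary C4, giving the 2,3-anti pair; C5/C6 are set by syn addition to the ring face opposite the C3 chain, now enlarged by the borabicyclononyl group and opposed only by the C4 methyl; C7/C8 are set by syn addition to the same face, away from that chain and from the C6 methyl just raised on the other face, so all substituents at C5–C8 end up equatorial. The step needs chemoselectivity (9-BBN ignores the trisubstituted ring alkenes at 0 °C), low temperature (the 6π ring opening that would scramble C4 relative to C3 and the elimination of β-alkoxyboranes are then slow, and geminal substitution at C4 keeps the pyran closed) and excess BH3 so that any ring mono-adduct is consumed at once.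

Step 5
Reactants: 11 triol
Product: 13 trans-fused ring A/ring B lactone alcohol (C3–OPMB; C7–OH free; configuration of 11 retained), via C1-lactol 12 (not isolated)
Conditions: TEMPO (2,2,6,6-tetramethylpiperidin-1-oxyl, cat.), PhI(OAc)2, CH2Cl2, rt
Reagents that add atoms: none
Why: Oxoammonium-mediated oxidative lactonisation of a 1,5-diol: only the unhindered primary C1–OH is oxidised, the aldehyde is trapped by the equatorial C5–OH as six-membered lactol 12 and this is oxidised on to the δ-lactone, while the hindered secondary C7–OH and all stereocentres, including epimerisable C2, stay untouched under these nearly neutral conditions.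

Step 6
Reactants: 14 heptanal; 15 ethynylmagnesium bromide
Product: 16 non-1-yn-3-ol (racemic)
Conditions: THF, 0 °C; then sat. aq. NH4Cl
Reagents that add atoms: none
Why: Grignard 1,2-addition of an alkynyl nucleophile to an unhindered aldehyde; the new carbinol centre (later C4') is left racemic on purpose because it is oxidised away.

Step 7
Reactants: 16 non-1-yn-3-ol
Product: 17 tert-butyl(dimethyl)(non-1-yn-3-yloxy)silane
Conditions: TBSCl, imidazole, DMF, rt
Reagents that add atoms: tert-butyldimethylsilyl chloride, CC(C)(C)[Si](C)(C)Cl
Why: Standard silylation of a secondary alcohol gives an ether that withstands n-BuLi, DCC/DMAP, DDQ and acetylation.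

Step 8
Reactants: 17 silyl ether
Product: 19 4-[(tert-butyldimethylsilyl)oxy]dec-2-ynoic acid, via lithium acetylide 18 (not isolated)
Conditions: n-BuLi, THF, −78 °C; CO2; then cold dilute HCl
Reagents that add atoms: carbon dioxide, O=C=O
Why: Deprotonation of the terminal alkyne and carboxylation of the lithium acetylide is the standard route to 2-alkynoic acids and leaves the silyl ether intact.

Step 9
Reactants: 13 lactone alcohol; 19 silyloxy-ynoic acid
Product: 20 C7 4-silyloxydec-2-ynoate of 13 (both C4' epimers)
Conditions: DCC, 4-(dimethylamino)pyridine (cat.), CH2Cl2, 0 °C → rt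
Reagents that add atoms: none
Why: Steglich esterification of the only free hydroxyl (equatorial C7–OH): the linear 2-ynoic acid can neither close to a pseudo-acid nor lose alkene geometry during acyl transfer, and no stereocentre of 13 is affected.

Step 10
Reactants: 20 PMB ether ester
Product: 21 C3 alcohol
Conditions: DDQ, CH2Cl2/pH 7 buffer, 0 °C → rt
Reagents that add atoms: none
Why: Oxidative PMB cleavage: DDQ abstracts hydride from the electron-rich benzylic position and water hydrolyses the resulting oxocarbenium ion, conditions under which ynoate, silyl ether and lactone are inert.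

Step 11
Reactants: 21 C3 alcohol
Product: 22 C3 acetate
Conditions: Ac2O, pyridine, 4-(dimethylamino)pyridine (cat.), CH2Cl2, 0 °C → rt
Reagents that add atoms: acetic anhydride, CC(=O)OC(C)=O
Why: Nucleophile-catalysed acetylation of the hindered C3–OH; pyridine at or below room temperature is too weak a base to epimerise C2, to eliminate the β-acetoxy group or to isomerise the silyloxy-ynoate.

Step 12
Reactants: 22 silyl ether acetate
Product: 23 C4' propargylic alcohol
Conditions: HF·pyridine, THF, 0 °C → rt (plastic vessel)
Reagents that add atoms: none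
Why: Fluoride-mediated desilylation under acidic conditions avoids the base-induced redox isomerisation of 4-hydroxy-2-ynoates to trans-4-oxo-2-enoates and spares acetate, lactone and ester.

Step 13
Reactants: 23 propargylic alcohol
Product: 24 C7 4-oxodec-2-ynoate (ynone)
Conditions: Dess–Martin periodinane, CH2Cl2, 0 °C → rt
Reagents that add atoms: none
Why: Dess–Martin oxidation of the propargylic alcohol is fast and neutral, erases the C4' stereocentre so that both epimers converge, and finds no other hydroxyl in the molecule.

Step 14
Reactants: 24 ynone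
Product: 25 botcinin J
Conditions: H2 (1 atm, stopped after one equivalent), 5% Pd/CaCO3 poisoned with Pb(OAc)2, EtOAc, 0 °C, dark; rapid filtration, neutral silica
Reagents that add atoms: none
Why: Lindlar-type semihydrogenation delivers both hydrogens to one face of the alkyne adsorbed on lead-poisoned palladium, so the Z alkene forms under neutral, base-free conditions as the very last operation and the cis-enedione has no later chance to isomerise.

Compound list
1 | 2-methylprop-2-en-1-ol | C=C(C)CO | starting material
2 | 4-methoxybenzyl chloride | COc1ccc(CCl)cc1 | starting material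
3 | PMB methallyl ether | C=C(C)COCc1ccc(OC)cc1 | intermediate
4 | tributyltin chloride | CCCC[Sn](Cl)(CCCC)CCCC | starting material
5 | 1-[(4-methoxybenzyl)oxy]-2-methylallyllithium | [Li]C(OCc1ccc(OC)cc1)C(C)=C | intermediate
6 | (Z)-tributyl{3-[(4-methoxybenzyl)oxy]-2-methylprop-2-en-1-yl}stannane | CCCC[Sn](CCCC)(CCCC)C/C(C)=C\OCc1ccc(OC)cc1 | intermediate
7 | 2,4,6-trimethylpyrylium tetrafluoroborate | Cc1cc(C)[o+]c(C)c1.F[B-](F)(F)F | starting material
8 | (3S,4S)-2H-pyran triene | CC1=CC(C)=C[C@](C)(O1)[C@@H](OCc2ccc(OC)cc2)C(C)=C | intermediate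
9 | C1-(9-borabicyclononyl) 2H-pyran | CC1=CC(C)=C[C@](C)(O1)[C@@H](OCc2ccc(OC)cc2)[C@@H](C)CB3C4CCCC3CCC4 | intermediate
10 | C1,C5,C7-triborane (ring boranes drawn as BH2) | [BH2][C@@H]1[C@@H](C)[C@H]([BH2])[C@@](C)([C@@H](OCc2ccc(OC)cc2)[C@@H](C)CB3C4CCCC3CCC4)O[C@H]1C | intermediate
11 | C1,C5,C7-triol with C3–OPMB | O[C@@H]1[C@@H](C)[C@H](O)[C@@](C)([C@@H](OCc2ccc(OC)cc2)[C@@H](C)CO)O[C@H]1C | intermediate
12 | C1-lactol (anomers) | O[C@@H]1[C@@H](C)[C@@H]2OC(O)[C@H](C)[C@H](OCc3ccc(OC)cc3)[C@@]2(C)O[C@H]1C | intermediate
13 | lactone alcohol (C3–OPMB, C7–OH) | O[C@@H]1[C@@H](C)[C@@H]2OC(=O)[C@H](C)[C@H](OCc3ccc(OC)cc3)[C@@]2(C)O[C@H]1C | intermediate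
14 | heptanal | CCCCCCC=O | starting material
15 | ethynylmagnesium bromide | C#C[Mg]Br | starting material
16 | non-1-yn-3-ol (racemic) | CCCCCCC(O)C#C | intermediate
17 | tert-butyl(dimethyl)(non-1-yn-3-yloxy)silane (racemic) | CCCCCCC(O[Si](C)(C)C(C)(C)C)C#C | intermediate
18 | lithium acetylide of 17 | CCCCCCC(O[Si](C)(C)C(C)(C)C)C#C[Li] | intermediate
19 | 4-[(tert-butyldimethylsilyl)oxy]dec-2-ynoic acid (racemic) | CCCCCCC(O[Si](C)(C)C(C)(C)C)C#CC(=O)O | intermediate
20 | C7 silyloxy-ynoate, C3–OPMB (C4' epimers) | CCCCCCC(O[Si](C)(C)C(C)(C)C)C#CC(=O)O[C@@H]1[C@@H](C)[C@@H]2OC(=O)[C@H](C)[C@H](OCc3ccc(OC)cc3)[C@@]2(C)O[C@H]1C | intermediate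
21 | C7 silyloxy-ynoate, C3–OH (C4' epimers) | CCCCCCC(O[Si](C)(C)C(C)(C)C)C#CC(=O)O[C@@H]1[C@@H](C)[C@@H]2OC(=O)[C@H](C)[C@H](O)[C@@]2(C)O[C@H]1C | intermediate
22 | C7 silyloxy-ynoate, C3–OAc (C4' epimers) | CCCCCCC(O[Si](C)(C)C(C)(C)C)C#CC(=O)O[C@@H]1[C@@H](C)[C@@H]2OC(=O)[C@H](C)[C@H](OC(C)=O)[C@@]2(C)O[C@H]1C | intermediate
23 | C7 4-hydroxydec-2-ynoate, C3–OAc (C4' epimers) | CCCCCCC(O)C#CC(=O)O[C@@H]1[C@@H](C)[C@@H]2OC(=O)[C@H](C)[C@H](OC(C)=O)[C@@]2(C)O[C@H]1C | intermediate
24 | C7 4-oxodec-2-ynoate, C3–OAc | CCCCCCC(=O)C#CC(=O)O[C@@H]1[C@@H](C)[C@@H]2OC(=O)[C@H](C)[C@H](OC(C)=O)[C@@]2(C)O[C@H]1C | intermediate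
25 | botcinin J | CCCCCCC(=O)/C=C\C(=O)O[C@@H]1[C@@H](C)[C@@H]2OC(=O)[C@H](C)[C@H](OC(C)=O)[C@@]2(C)O[C@H]1C | target

Total step count: 14. Longest linear sequence: 11 (steps 1–5 and 9–14).

Steps most likely to fail

1. Step 4.
- Borane may approach ring A from the face of the C3 chain, since only chain versus methyl tells the faces apart.
- First attack may occur at C7=C8. That makes an allylborane, which can shift boron 1,3 and lose stereochemical information.
- The β-alkoxyboranes may eliminate with cleavage of C4–O8 or C8–O8.
- The pyran may open thermally before the ring is hydroborated.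

The fallback uses known reactions only. It sets out from 8 and returns at 11.
- Sensitised photooxygenation is known for cyclic 1,3-dienes and for 2H-pyran valence isomers of cis-dienones. With O2, 5,10,15,20-tetraphenylporphyrin and visible light in CH2Cl2 at −78 °C it adds O2 across C5/C8 to give the C5,C8-endoperoxide F1.
- Et3N turns F1 by Kornblum–DeLaMare rearrangement into the C5-keto C8-hemiketal enone F2, the compound type of an Achmatowicz product.
- Et3SiH/BF3·OEt2 at −78 °C removes the hemiketal hydroxyl with axial hydride delivery. This gives the C8-deoxy enone F3, with the C8 methyl cis to the C3 chain.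
- Conjugate borylation uses bis(pinacolato)diboron, CuCl, NaOt-Bu, bis[2-(diphenylphosphino)phenyl] ether and MeOH in THF. It places boron on C7 anti to the C8 methyl and gives the β-boryl ketone F4, whose C6 methyl settles equatorial by enolisation.
- NaBO3·4H2O gives the β-hydroxy ketone F5.
- NaBH4 in MeOH attacks axially and gives the C5,C7-diol F6.
- The precedented 9-BBN addition to the isopropenyl ether gives the C1-borane F7, which NaOH/H2O2 oxidises to 11.

2. Step 3.
- Binding of BF4− may be weak and an uncatalysed pathway may erode the enantioselectivity.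
- The C3/C4 relative topicity may be poor.
- Attack at the γ-carbon may compete.
- C4 may epimerise through ring opening during handling.

The fallback sets out from 6 and 7 and returns at 11. The addition is run without catalyst in MeCN/CH2Cl2 at −40 °C. This is an ordinary π-nucleophile addition to a preformed pyrylium salt. It gives 8 together with its mirror image, the (3R,4R)-2H-pyran F8. The racemate passes through step 4 unchanged, by way of the mirror-image C1-borane F9 and the mirror-image triborane F10, to 11 and the mirror-image triol F11. The two triols are separated by preparative chromatography on an amylose tris(3,5-dimethylphenylcarbamate) phase, and 11 goes on.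

3. Step 14.
- The strongly activated ene-dione may be reduced further to the saturated 1,4-dicarbonyl chain.
- The alkene may isomerise from Z to E on the catalyst or on silica.

The fallback sets out from 22 and returns at 25. The alkene geometry is set before the ketone exists. The unactivated ynoate 22 is semihydrogenated over the same poisoned palladium to the (Z)-4-silyloxy-2-enoate F12. HF·pyridine frees the (Z)-4-hydroxy-2-enoate F13, and the crude alcohol is oxidised at once with Dess–Martin periodinane to 25. The hazard then lies in butenolide formation from F13 with expulsion of the C7 alcohol, so F13 is neither stored nor chromatographed.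

Further compounds
F1 | step 4 | C5,C8-endoperoxide of 8 | C[C@@]12OO[C@@H](C(C)=C1)[C@](C)(O2)[C@@H](OCc3ccc(OC)cc3)C(C)=C
F2 | step 4 | C5-keto C8-hemiketal enone (anomers) | CC1=CC(C)(O)O[C@@](C)(C1=O)[C@@H](OCc2ccc(OC)cc2)C(C)=C
F3 | step 4 | C8-deoxy enone | CC1=C[C@H](C)O[C@@](C)(C1=O)[C@@H](OCc2ccc(OC)cc2)C(C)=C
F4 | step 4 | C7-(pinacolboryl) C5-ketone | CC1(C)OB(OC1(C)C)[C@@H]2[C@@H](C)C(=O)[C@@](C)([C@@H](OCc3ccc(OC)cc3)C(C)=C)O[C@H]2C
F5 | step 4 | C7-hydroxy C5-ketone | O[C@@H]1[C@@H](C)C(=O)[C@@](C)([C@@H](OCc2ccc(OC)cc2)C(C)=C)O[C@H]1C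
F6 | step 4 | C5,C7-diol with intact isopropenyl group | O[C@@H]1[C@@H](C)[C@H](O)[C@@](C)([C@@H](OCc2ccc(OC)cc2)C(C)=C)O[C@H]1C
F7 | step 4 | C1-(9-borabicyclononyl) C5,C7-diol | O[C@@H]1[C@@H](C)[C@H](O)[C@@](C)([C@@H](OCc2ccc(OC)cc2)[C@@H](C)CB3C4CCCC3CCC4)O[C@H]1C
F8 | step 3 | (3R,4R)-2H-pyran, mirror image of 8 | CC1=CC(C)=C[C@@](C)(O1)[C@H](OCc2ccc(OC)cc2)C(C)=C
F9 | step 3 | mirror image of 9 | CC1=CC(C)=C[C@@](C)(O1)[C@H](OCc2ccc(OC)cc2)[C@H](C)CB3C4CCCC3CCC4
F10 | step 3 | mirror image of 10 | [BH2][C@H]1[C@H](C)[C@@H]([BH2])[C@](C)([C@H](OCc2ccc(OC)cc2)[C@H](C)CB3C4CCCC3CCC4)O[C@@H]1C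
F11 | step 3 | mirror image of 11 | O[C@H]1[C@H](C)[C@@H](O)[C@](C)([C@H](OCc2ccc(OC)cc2)[C@H](C)CO)O[C@@H]1C
F12 | step 14 | C7 (Z)-4-silyloxydec-2-enoate, C3–OAc (C4' epimers) | CCCCCCC(O[Si](C)(C)C(C)(C)C)/C=C\C(=O)O[C@@H]1[C@@H](C)[C@@H]2OC(=O)[C@H](C)[C@H](OC(C)=O)[C@@]2(C)O[C@H]1C
F13 | step 14 | C7 (Z)-4-hydroxydec-2-enoate, C3–OAc (C4' epimers) | CCCCCCC(O)/C=C\C(=O)O[C@@H]1[C@@H](C)[C@@H]2OC(=O)[C@H](C)[C@H](OC(C)=O)[C@@]2(C)O[C@H]1C
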